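**Plan**
- Ring locants: C1 = CH–C(=O)Ar, C2 = CH–prenyl, C3 = C–CH3, C4 = CH=, C5 = CH2, C6 = CHPh. The retrosynthesis first unmasks the phenol (O–CH3) and trades the prenyl group for a CH2CO2H arm. It then cuts the two opposite ring bonds C4–C5 and C1–C2 together, and last the aryl–carbinol bond.
- Enabling feature: the ketone carbon, C1, C6 and C5 are four carbons in a row. The carbonyl carbon can therefore be folded back onto C5 as a prochiral 1-aryl-3-phenylcyclobutanol. C4=C3(CH3)–C2 is an alkenyl unit whose C2 becomes electrophilic once prenyl is replaced by a Z-acrylate arm.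
- Forward: bromobenzofuran + 3-phenylcyclobutanone give the cyclobutanol, and propargyl alcohol gives a (2Z,4Z)-iododienoate. One Pd/Cs2CO3 operation opens the four-membered ring, joins C5 to C4 and closes C1–C2, so the cyclohexene arises in that step. Then CO2Me becomes prenyl and OMe becomes OH.
- Stereochemistry: C6 comes from the chiral ligand (desymmetrisation of enantiotopic C–C bonds). C2 comes from C6 through a chair-like Michael closure steered by Z-ester/C3-methyl allylic strain. C1 is set by base equilibration to the equatorial ketone. The ring alkene geometry comes from the anti-carbomagnesiation.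

Key step: step 7

Assumption: the sense of induction of the ferrocenyl P,N ligand on this cyclobutanol cannot be predicted. The antipode that gives the (R)-configured phenyl-bearing carbon is fixed in a trial run and is the one used.

Step 1
Reactants: 1 4,6-dimethoxy-1-benzofuran-3(2H)-one
Product: 3 4,6-dimethoxy-1-benzofuran, via dihydrobenzofuranol 2 (not isolated)
Conditions: NaBH4, MeOH, 0 °C to rt; then 2 M HCl, THF, rt
Reagents that add atoms: none
Why: Borohydride reduction of the aryl ketone gives the benzylic alcohol, which should lose water under acid because aromatisation to the benzofuran drives the dehydration (reduction–dehydration of a coumaranone).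

Step 2
Reactants: 3 4,6-dimethoxy-1-benzofuran
Product: 4 7-bromo-4,6-dimethoxy-1-benzofuran
Conditions: NBS (1.0 equiv), MeCN, −20 to 0 °C, dark
Reagents that add atoms: N-bromosuccinimide O=C1CCC(=O)N1Br
Why: Electrophilic aromatic bromination with NBS in a polar solvent should go to C7, which is para to the 4-methoxy group, ortho to two oxygens and less hindered than C5 between the two methoxy groups.

Step 3
Reactants: 4 7-bromo-4,6-dimethoxy-1-benzofuran; 5 3-phenylcyclobutan-1-one
Product: 7 cis-1-(4,6-dimethoxy-1-benzofuran-7-yl)-3-phenylcyclobutan-1-ol (OH and phenyl on the same face, achiral), via aryllithium 6 (not isolated)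
Conditions: n-BuLi, THF, −78 °C; then 5, −78 to −20 °C; aq NH4Cl
Reagents that add atoms: none
Why: Bromine–lithium exchange is faster than deprotonation of the furan C2–H at −78 °C, and 1,2-addition of the aryllithium to the strained ketone should occur anti to the 3-phenyl group, which gives the achiral carbinol with two enantiotopic carbinol–CH2 bonds.

Step 4
Reactants: 8 prop-2-yn-1-ol
Product: 10 (2Z)-3-iodo-2-methylprop-2-en-1-ol, via alkenylmagnesium chelate 9 (not isolated)
Conditions: MeMgBr (2.5 equiv), CuI (10 mol %), THF, −10 °C to rt; then I2, −10 °C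
Reagents that add atoms: methylmagnesium bromide C[Mg]Br; iodine II
Why: Copper-catalysed, alkoxide-directed anti-carbomagnesiation places methyl on the internal carbon and magnesium on the terminal one in a five-membered chelate, and iodinolysis with retention fixes iodine cis to CH2OH.

Step 5
Reactants: 10 (2Z)-3-iodo-2-methylprop-2-en-1-ol
Product: 11 (2Z)-3-iodo-2-methylprop-2-enal
Conditions: activated MnO2 (excess), CH2Cl2, rt, dark; filtered and used at once
Reagents that add atoms: none
Why: Allylic alcohol oxidation with MnO2 is neutral and should keep the Z geometry of the sensitive β-iodoenal.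

Step 6
Reactants: 11 (2Z)-3-iodo-2-methylprop-2-enal
Product: 12 methyl (2Z,4Z)-5-iodo-4-methylpenta-2,4-dienoate
Conditions: (CF3CH2O)2P(O)CH2CO2Me, KHMDS, 18-crown-6, THF, −78 °C
Reagents that add atoms: methyl 2-[bis(2,2,2-trifluoroethoxy)phosphoryl]acetate COC(=O)CP(=O)(OCC(F)(F)F)OCC(F)(F)F
Why: The Still–Gennari variant of the Horner–Wadsworth–Emmons olefination eliminates under kinetic control and should give the new 2Z double bond without touching the 4Z iodoalkene.

Step 7
Reactants: 7 cis-1-(4,6-dimethoxy-1-benzofuran-7-yl)-3-phenylcyclobutan-1-ol; 12 methyl (2Z,4Z)-5-iodo-4-methylpenta-2,4-dienoate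
Product: 14 methyl 2-[(1S,5R,6R)-6-(4,6-dimethoxy-1-benzofuran-7-carbonyl)-2-methyl-5-phenylcyclohex-2-en-1-yl]acetate, via ring-opened keto dienoate 13 (not isolated)
Conditions: Pd2(dba)3·CHCl3 (2.5 mol %), PPFA (6 mol %; the antipode that gives (R)-13), Cs2CO3 (2.5 equiv), toluene, 60 °C
Reagents that add atoms: none
Why: Proposed new method: Pd(0) inserts into the C–I bond of 12, the caesium alkoxide of 7 replaces iodide, strain-driven β-carbon elimination cleaves one of the two enantiotopic carbinol–CH2 bonds, and C(sp3)–C(sp2) reductive elimination with retention of the Z-alkenyl geometry forges ring bond C4–C5 and unveils aryl ketone 13, whose caesium enolate then adds to the β-carbon of its own Z-enoate and forges C1–C2. The closest known reaction types are the Pd-catalysed ring-opening arylation and alkenylation of tert-cyclobutanols under Cs2CO3 (enantioselective with ferrocenyl P,N ligands) and the carbonate-mediated intramolecular Michael addition of aryl ketones; only their merger is new, and it is reasonable because the first event creates the enolisable ketone in the same basic medium, tethered five atoms from the acceptor. The four-membered ring opens and the cyclohexene closes in a 6-(enolexo)-exo-trig mode, which is possible only because C5 and C2 are cis on the C3=C4 double bond. C6 is set by the ligand (desymmetrisation); C2 is set by C6 through a chair-like transition state with phenyl equatorial, in which A(1,3) strain between the cis ester of the Z-enoate and the C3-methyl group turns the acceptor plane perpendicular to the ring alkene so that the CH2CO2Me arm ends pseudoaxial and trans to phenyl; C1 is epimerisable and should settle under the carbonate as the equatorial ketone, trans to phenyl and cis to the arm. The step needs reductive elimination to outrun β-hydride elimination and aryl–carbinol cleavage, which ring strain and the electron-poor dienyl ligand on palladium should secure, and it needs attack at C2 only, which the tether length enforces.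

Step 8
Reactants: 14 methyl 2-[(1S,5R,6R)-6-(4,6-dimethoxy-1-benzofuran-7-carbonyl)-2-methyl-5-phenylcyclohex-2-en-1-yl]acetate
Product: 15 2-[(1S,5R,6R)-6-(4,6-dimethoxy-1-benzofuran-7-carbonyl)-2-methyl-5-phenylcyclohex-2-en-1-yl]acetic acid
Conditions: LiOH, THF–MeOH–H2O, rt; then 1 M HCl
Reagents that add atoms: lithium hydroxide [Li+].[OH-]
Why: Saponification of the unhindered primary methyl ester leaves the hindered aryl ketone alone, and the only base-labile centre (C1 of the target ring) already sits in its more stable configuration.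

Step 9
Reactants: 15 2-[(1S,5R,6R)-6-(4,6-dimethoxy-1-benzofuran-7-carbonyl)-2-methyl-5-phenylcyclohex-2-en-1-yl]acetic acid
Product: 17 (4,6-dimethoxy-1-benzofuran-7-yl)[(1R,2S,6R)-3-methyl-2-(3-methylbut-2-en-1-yl)-6-phenylcyclohex-3-en-1-yl]methanone, via N-acyloxyphthalimide ester 16 (not isolated)
Conditions: N-hydroxyphthalimide, DIC, DMAP (cat.), CH2Cl2, rt; then Ni(acac)2 (10 mol %), 2,2'-bipyridine (10 mol %), (2-methylprop-1-enyl)ZnCl (from the Grignard reagent and ZnCl2), THF–DMF, rt
Reagents that add atoms: N-hydroxyphthalimide O=C1c2ccccc2C(=O)N1O (stays in 16 only); 2-methylprop-1-enylmagnesium bromide CC(C)=C[Mg]Br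
Why: Nickel-catalysed decarboxylative alkenylation of a redox-active ester turns CH2–CO2H into CH2–CH=CMe2 through a primary radical that is remote from every stereocentre, and organozinc reagents tolerate the ketone.

Step 10
Reactants: 17 (4,6-dimethoxy-1-benzofuran-7-yl)[(1R,2S,6R)-3-methyl-2-(3-methylbut-2-en-1-yl)-6-phenylcyclohex-3-en-1-yl]methanone
Product: 18 (6-hydroxy-4-methoxy-1-benzofuran-7-yl)[(1R,2S,6R)-3-methyl-2-(3-methylbut-2-en-1-yl)-6-phenylcyclohex-3-en-1-yl]methanone (CNP0247234.1)
Conditions: BCl3 (1.2 equiv), CH2Cl2, −78 to −40 °C; then H2O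
Reagents that add atoms: none
Why: Chelation-controlled ether cleavage: boron binds the ketone oxygen and the only ortho methoxy group (C6–OMe) in a six-membered chelate, so chloride should remove that methyl group alone while the 4-methoxy group stays.

**Compound list**
1 | 4,6-dimethoxy-1-benzofuran-3(2H)-one | COc1cc(OC)c2C(=O)COc2c1 | starting material
2 | 4,6-dimethoxy-2,3-dihydro-1-benzofuran-3-ol (racemic) | COc1cc(OC)c2C(O)COc2c1 | intermediate
3 | 4,6-dimethoxy-1-benzofuran | COc1cc(OC)c2ccoc2c1 | intermediate
4 | 7-bromo-4,6-dimethoxy-1-benzofuran | COc1cc(OC)c(Br)c2occc12 | intermediate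
5 | 3-phenylcyclobutan-1-one | O=C1CC(c2ccccc2)C1 | starting material
6 | (4,6-dimethoxy-1-benzofuran-7-yl)lithium | COc1cc(OC)c([Li])c2occc12 | intermediate
7 | cis-1-(4,6-dimethoxy-1-benzofuran-7-yl)-3-phenylcyclobutan-1-ol | COc1cc(OC)c([C@]3(O)C[C@@H](c4ccccc4)C3)c2occc12 | intermediate
8 | prop-2-yn-1-ol | C#CCO | starting material
9 | 4-methyl-1-oxa-2-magnesacyclopent-3-ene (alkenylmagnesium alkoxide chelate) | CC1=C[Mg]OC1 | intermediate
10 | (2Z)-3-iodo-2-methylprop-2-en-1-ol | OC/C(C)=C\I | intermediate
11 | (2Z)-3-iodo-2-methylprop-2-enal | O=C/C(C)=C\I | intermediate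
12 | methyl (2Z,4Z)-5-iodo-4-methylpenta-2,4-dienoate | COC(=O)/C=C\C(C)=C/I | intermediate
13 | methyl (2Z,4Z,7R)-9-(4,6-dimethoxy-1-benzofuran-7-yl)-4-methyl-9-oxo-7-phenylnona-2,4-dienoate | COC(=O)/C=C\C(C)=C/C[C@H](CC(=O)c1c(OC)cc(OC)c2ccoc12)c1ccccc1 | intermediate
14 | methyl 2-[(1S,5R,6R)-6-(4,6-dimethoxy-1-benzofuran-7-carbonyl)-2-methyl-5-phenylcyclohex-2-en-1-yl]acetate | COc1cc(OC)c(C(=O)[C@@H]2[C@H](CC(=O)OC)C(C)=CC[C@H]2c2ccccc2)c2occc12 | intermediate
15 | 2-[(1S,5R,6R)-6-(4,6-dimethoxy-1-benzofuran-7-carbonyl)-2-methyl-5-phenylcyclohex-2-en-1-yl]acetic acid | COc1cc(OC)c(C(=O)[C@@H]2[C@H](CC(=O)O)C(C)=CC[C@H]2c2ccccc2)c2occc12 | intermediate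
16 | 1,3-dioxoisoindolin-2-yl ester of 15 | COc1cc(OC)c(C(=O)[C@@H]2[C@H](CC(=O)ON3C(=O)c4ccccc4C3=O)C(C)=CC[C@H]2c2ccccc2)c2occc12 | intermediate
17 | (4,6-dimethoxy-1-benzofuran-7-yl)[(1R,2S,6R)-3-methyl-2-(3-methylbut-2-en-1-yl)-6-phenylcyclohex-3-en-1-yl]methanone | COc1cc(OC)c(C(=O)[C@@H]2[C@H](CC=C(C)C)C(C)=CC[C@H]2c2ccccc2)c2occc12 | intermediate
18 | (6-hydroxy-4-methoxy-1-benzofuran-7-yl)[(1R,2S,6R)-3-methyl-2-(3-methylbut-2-en-1-yl)-6-phenylcyclohex-3-en-1-yl]methanone | COc1cc(O)c(C(=O)[C@@H]2[C@H](CC=C(C)C)C(C)=CC[C@H]2c2ccccc2)c2occc12 | target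

Total step count: 10. Longest linear sequence: 7 steps (steps 1, 2, 3, 7, 8, 9, 10; the branch through steps 4, 5, 6 is equally long).

**Steps most likely to fail**

Step 7.
- What may go wrong: β-hydride elimination of the alkylpalladium intermediate; cleavage of the aryl–carbinol bond instead of a ring bond; low enantiotopic discrimination; Z-to-E drift of the enoate under the base, which would weaken the facial selectivity of the ring closure.
- Fallback (known chemistry): it sets out from 3 and comes back at 18. Friedel–Crafts acetylation of 3 (AcCl, SnCl4, CH2Cl2, −20 °C) would give 1-(4,6-dimethoxy-1-benzofuran-7-yl)ethan-1-one F1. Chelation-controlled cleavage with BCl3 would give 1-(6-hydroxy-4-methoxy-1-benzofuran-7-yl)ethan-1-one F2. Claisen–Schmidt condensation with benzaldehyde (KOH, EtOH) would give (2E)-1-(6-hydroxy-4-methoxy-1-benzofuran-7-yl)-3-phenylprop-2-en-1-one F3. An endo-selective Diels–Alder reaction of this 2'-hydroxychalcone with commercial (E)-β-ocimene, promoted by a chiral BINOL-type borate complex bound to the hydroxy ketone, should then deliver 18 directly.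

Step 2.
- What may go wrong: bromination or addition at the electron-rich furan C2=C3 bond, or attack at C5, in competition with C7.
- Fallback: it sets out from 1 and comes back at 4. The halogen is introduced before the furan double bond exists. NBS in DMF on 1 would give 7-bromo-4,6-dimethoxy-1-benzofuran-3(2H)-one F4. NaBH4 would give 7-bromo-4,6-dimethoxy-2,3-dihydro-1-benzofuran-3-ol F5, and acid-induced dehydration would give 4.

Step 10.
- What may go wrong: Lewis or protic acid attack on the prenyl and ring alkenes (hydrochlorination, cation cyclisation) during the ether cleavage.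
- Fallback: it sets out from 14 and comes back at 18. The order is changed so that the prenyl group never meets BCl3. BCl3 on 14 would give methyl 2-[(1S,5R,6R)-6-(6-hydroxy-4-methoxy-1-benzofuran-7-carbonyl)-2-methyl-5-phenylcyclohex-2-en-1-yl]acetate F6. LiOH would give the corresponding acetic acid F7. The hydrogen-bonded phenol should stay inert while NHPI/DIC forms the 1,3-dioxoisoindolin-2-yl ester F8. The nickel-catalysed alkenylation, run with one extra equivalent of the zinc reagent, would then give 18.

**Further compounds**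
F1 | step 7 | 1-(4,6-dimethoxy-1-benzofuran-7-yl)ethan-1-one | CC(=O)c1c(OC)cc(OC)c2ccoc12
F2 | step 7 | 1-(6-hydroxy-4-methoxy-1-benzofuran-7-yl)ethan-1-one | CC(=O)c1c(O)cc(OC)c2ccoc12
F3 | step 7 | (2E)-1-(6-hydroxy-4-methoxy-1-benzofuran-7-yl)-3-phenylprop-2-en-1-one | O=C(/C=C/c1ccccc1)c1c(O)cc(OC)c2ccoc12
F4 | step 2 | 7-bromo-4,6-dimethoxy-1-benzofuran-3(2H)-one | COc1cc(OC)c2C(=O)COc2c1Br
F5 | step 2 | 7-bromo-4,6-dimethoxy-2,3-dihydro-1-benzofuran-3-ol (racemic) | COc1cc(OC)c2C(O)COc2c1Br
F6 | step 10 | methyl 2-[(1S,5R,6R)-6-(6-hydroxy-4-methoxy-1-benzofuran-7-carbonyl)-2-methyl-5-phenylcyclohex-2-en-1-yl]acetate | COc1cc(O)c(C(=O)[C@@H]2[C@H](CC(=O)OC)C(C)=CC[C@H]2c2ccccc2)c2occc12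
F7 | step 10 | 2-[(1S,5R,6R)-6-(6-hydroxy-4-methoxy-1-benzofuran-7-carbonyl)-2-methyl-5-phenylcyclohex-2-en-1-yl]acetic acid | COc1cc(O)c(C(=O)[C@@H]2[C@H](CC(=O)O)C(C)=CC[C@H]2c2ccccc2)c2occc12
F8 | step 10 | 1,3-dioxoisoindolin-2-yl ester of F7 | COc1cc(O)c(C(=O)[C@@H]2[C@H](CC(=O)ON3C(=O)c4ccccc4C3=O)C(C)=CC[C@H]2c2ccccc2)c2occc12
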